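**Retrosynthetic overview**
- Target ⇒ veprisine + the quinone methide from the 4-hydroxyquinolone and 3-methylbutanal: acid-catalysed, enantioselective stepwise oxa-[4+2]; forms C-a–C-b and O–C-c and closes pyran ring A last.
- Veprisine ⇒ 3-hydroxy-2,2-dimethyl-2,3-dihydrofuroquinolone: cationic one-carbon ring expansion (diazo carbon inserted, 1,2-shift), dihydrofuran → pyran ring B.
- Dihydrofuranol ⇒ 4-hydroxy-7,8-dimethoxy-1-methylquinolin-2-one + 2-bromo-2-methylpropanal (interrupted Feist–Bénary).
- Quinolone ⇒ 2,3-dimethoxy-N-methylaniline + malonic acid; aniline ⇒ veratrole (ortho-lithiation, electrophilic amination) ⇒ catechol.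
- Ring order: pyridone ring, dihydrofuran, pyran ring B (by ring expansion), pyran ring A.

Labels: C-a = CH bearing isobutyl; C-b = ring-fusion CH bonded to CMe2; C-c = ring-fusion CH bonded to oxygen and to C-3 of the veprisine quinolone; the target is (aS,bS,cR) with the C-b and C-c hydrogens cis.
Assumption: the (R)-acid in step 6 is written as the antipode that gives (aS,bS,cR); if the sense of induction is found to be opposite, the (S)-acid is used.

**Step 1**
Reactants: 1 catechol (benzene-1,2-diol)
Product: 2 1,2-dimethoxybenzene (veratrole)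
Conditions: MeI (2.5 equiv), K2CO3 (3 equiv), acetone, reflux
Reagents that add atoms: iodomethane, CI
Why: Williamson ether synthesis on both phenols; no stereocentre.

**Step 2**
Reactants: 2 1,2-dimethoxybenzene
Product: 4 2,3-dimethoxy-N-methylaniline, via aryllithium 3 (not isolated)
Conditions: n-BuLi (1.1 equiv), TMEDA, Et2O, 0 °C to rt; then MeN(Li)OMe [from MeNHOMe·HCl (2 equiv) + MeLi (4 equiv), Et2O, −78 °C], −78 to −15 °C; H2O
Reagents that add atoms: N,O-dimethylhydroxylamine hydrochloride (used as its lithium amide), CNOC.Cl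
Why: Directed ortho-metalation next to the methoxy groups, then electrophilic amination of the aryllithium by the lithium alkoxyamide with methoxide as leaving group; no stereocentre.

**Step 3**
Reactants: 4 2,3-dimethoxy-N-methylaniline, 5 malonic acid
Product: 7 4-hydroxy-7,8-dimethoxy-1-methylquinolin-2(1H)-one, via malonamic acid 6 (not isolated)
Conditions: POCl3 (3 equiv), 90 °C, 3 h; then ice, aq. NaOH, HCl to pH 3
Reagents that add atoms: none
Why: N-acylation by activated malonic acid, then intramolecular Friedel–Crafts acylation at the only free position ortho to nitrogen (para to a methoxy group), a Ziegler–Gelfert-type quinolone synthesis; no stereocentre.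

**Step 4**
Reactants: 7 4-hydroxy-7,8-dimethoxy-1-methylquinolin-2(1H)-one, 8 2-bromo-2-methylpropanal
Product: 10 3-hydroxy-6,7-dimethoxy-2,2,5-trimethyl-2,3-dihydrofuro[3,2-c]quinolin-4(5H)-one (racemic), via bromohydrin 9 (not isolated)
Conditions: K2CO3 (1.5 equiv), DMF, 0 to 40 °C, 7 added slowly to 8 (1.5 equiv); aq. NH4Cl
Reagents that add atoms: none
Why: Interrupted Feist–Bénary reaction: C-3 aldol addition to the aldehyde, then O-4 displaces the tertiary bromide, and the quaternary C-2 blocks dehydration to a furan; the carbinol centre forms racemic and is erased in step 5.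

**Step 5**
Reactants: 10 3-hydroxy-6,7-dimethoxy-2,2,5-trimethyl-2,3-dihydrofuro[3,2-c]quinolin-4(5H)-one
Product: 12 7,8-dimethoxy-2,2,6-trimethyl-2H-pyrano[3,2-c]quinolin-5(6H)-one (veprisine), via silyl diazonium adduct 11 (not isolated)
Conditions: Sc(OTf)3 (10 mol%), TMSCHN2 (2.0 equiv, 2 M in hexanes), CH2Cl2, −40 to 0 °C
Reagents that add atoms: trimethylsilyldiazomethane, C[Si](C)(C)C=[N+]=[N-]
Why: Proposed new method: Sc(OTf)3 ionises the benzylic carbinol of 10 to a cation stabilised by the 4-alkoxyquinolone, the carbon of TMSCHN2 adds to give diazonium 11, and loss of N2 is assisted by a 1,2-shift of the electron-rich quinolone C-3 (phenonium-type bridging; migration of the CMe2 carbon gives the same skeleton), which enlarges the dihydrofuran to the pyran and leaves a beta-silyl cation that loses silicon to place the C-3/C-4 double bond, erasing the stereocentre of 10; closest known reaction types are Lewis-acid C–C insertion of diazo compounds into electron-rich benzylic electrophiles via phenonium ions and the Tiffeneau–Demjanov ring expansion.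

**Step 6**
Reactants: 7 4-hydroxy-7,8-dimethoxy-1-methylquinolin-2(1H)-one, 12 veprisine, 13 3-methylbutanal
Product: 15 target CNP0275598.1 [(aS,bS,cR) cis-fused dimer], via quinone methide 14 (not isolated)
Conditions: 12 (1.5 equiv), 13 (1.3 equiv), (R)-3,3'-bis(2,4,6-triisopropylphenyl)-BINOL N-triflylphosphoramide (10 mol%), 5 Å molecular sieves, CH2Cl2, −20 °C to rt, 7 (1.0 equiv) added in portions over 6 h
Reagents that add atoms: none
Why: Proposed new method: the chiral acid catalyses Knoevenagel condensation of 7 with 13 to quinone methide 14 and holds protonated 14 in a hydrogen-bonded chiral ion pair, the nucleophilic C-3 of the styrene-like alkene of 12 adds to C-a on one face with isobutyl anti to CMe2 (the gem-dimethyl group blocks the endo arrangement; sets C-a and C-b), and O-4 then closes on the benzylic cation from the face of the tether (cis ring fusion, sets C-c) to give the 2-quinolone isomer; closest known reaction types are chiral phosphoric acid catalysed oxa-[4+2] reactions of in situ ortho-quinone methides with styrenes and the racemic domino Knoevenagel/hetero-Diels–Alder reaction.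

**Compound list**
1 | catechol (benzene-1,2-diol) | Oc1ccccc1O | starting material
2 | 1,2-dimethoxybenzene (veratrole) | COc1ccccc1OC | intermediate
3 | (2,3-dimethoxyphenyl)lithium | COc1cccc([Li])c1OC | intermediate
4 | 2,3-dimethoxy-N-methylaniline | CNc1cccc(OC)c1OC | intermediate
5 | malonic acid | OC(=O)CC(=O)O | starting material
6 | 3-[(2,3-dimethoxyphenyl)(methyl)amino]-3-oxopropanoic acid | CN(C(=O)CC(=O)O)c1cccc(OC)c1OC | intermediate
7 | 4-hydroxy-7,8-dimethoxy-1-methylquinolin-2(1H)-one | COc1ccc2c(O)cc(=O)n(C)c2c1OC | intermediate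
8 | 2-bromo-2-methylpropanal | CC(C)(Br)C=O | starting material
9 | 3-(2-bromo-1-hydroxy-2-methylpropyl)-4-hydroxy-7,8-dimethoxy-1-methylquinolin-2(1H)-one (racemic) | COc1ccc2c(O)c(C(O)C(C)(C)Br)c(=O)n(C)c2c1OC | intermediate
10 | 3-hydroxy-6,7-dimethoxy-2,2,5-trimethyl-2,3-dihydrofuro[3,2-c]quinolin-4(5H)-one (racemic) | COc1ccc2c3OC(C)(C)C(O)c3c(=O)n(C)c2c1OC | intermediate
11 | (6,7-dimethoxy-2,2,5-trimethyl-4-oxo-2,3,4,5-tetrahydrofuro[3,2-c]quinolin-3-yl)(trimethylsilyl)methanediazonium | COc1ccc2c3OC(C)(C)C(C([N+]#N)[Si](C)(C)C)c3c(=O)n(C)c2c1OC | intermediate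
12 | 7,8-dimethoxy-2,2,6-trimethyl-2H-pyrano[3,2-c]quinolin-5(6H)-one (veprisine) | COc1ccc2c3OC(C)(C)C=Cc3c(=O)n(C)c2c1OC | intermediate
13 | 3-methylbutanal | CC(C)CC=O | starting material
14 | 7,8-dimethoxy-1-methyl-3-(3-methylbutylidene)quinoline-2,4(1H,3H)-dione (E/Z mixture) | COc1ccc2C(=O)C(=CCC(C)C)C(=O)N(C)c2c1OC | intermediate
15 | CNP0275598.1: (aS,bS,cR) cis-fused dimer; C-3 and C-4 of the pyran ring of 12 carry C-a [CH(isobutyl), bonded to C-3 of a second unit of 7] and O-4 of that unit | COc1ccc2c3c(c(=O)n(C)c2c1OC)[C@@H](CC(C)C)[C@H]1[C@@H](O3)c2c(c3ccc(OC)c(OC)c3n(C)c2=O)OC1(C)C | target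

**Totals**
Total steps: 6. Longest linear sequence: 6 (1 → 2 → 4 → 7 → 10 → 12 → 15; step 6 joins 12 with a second portion of 7).

**Three steps most likely to fail**

Step 5 (new ring expansion). Risks are a competing 1,2-hydride shift giving the exocyclic 3-methylene isomer, O-methylation of 10, and acid sensitivity of 12. The fallback sets out from 7 and comes back at 12. Compound 7 is condensed with 3-methylbut-2-enal in pyridine at 110 °C. The Knoevenagel product 7,8-dimethoxy-1-methyl-3-(3-methylbut-2-en-1-ylidene)quinoline-2,4(1H,3H)-dione F1 closes by oxa-6π-electrocyclisation to 12. This is known chemistry for pyranoquinolones of this family.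

Step 6 (new asymmetric coupling). Risks are low enantioselectivity, the endo diastereomer, the reversible bis-adduct of 14 with a second 7, and acid dimerisation of 12. The fallback sets out from 7, 12 and 13 and comes back at 15. The three components are heated with ethylenediammonium diacetate (10 mol%) in toluene at 80 °C in a racemic domino Knoevenagel/hetero-Diels–Alder reaction. This gives the racemate, that is 15 together with the enantiomer of 15 F2. Preparative chiral SFC on an amylose tris(3,5-dimethylphenylcarbamate) phase then delivers 15.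

Step 4 (hindered interrupted Feist–Bénary). Risks are slow O-closure at the tertiary carbon and addition of a second 7 to the benzylic position. The fallback sets out from 7 and comes back at 10. Compound 7 is C-acylated with 2-bromo-2-methylpropanoyl bromide (AlCl3, 1,2-dichloroethane, 60 °C) to 3-(2-bromo-2-methylpropanoyl)-4-hydroxy-7,8-dimethoxy-1-methylquinolin-2(1H)-one F3. K2CO3 in DMF closes this by O-alkylation to 6,7-dimethoxy-2,2,5-trimethylfuro[3,2-c]quinoline-3,4(2H,5H)-dione F4. Reduction with NaBH4 and CeCl3·7H2O in MeOH at 0 °C gives 10.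

**Further compounds**
F1 | step 5 | 7,8-dimethoxy-1-methyl-3-(3-methylbut-2-en-1-ylidene)quinoline-2,4(1H,3H)-dione | COc1ccc2C(=O)C(=CC=C(C)C)C(=O)N(C)c2c1OC
F2 | step 6 | enantiomer of 15 (ent-15, the other half of the racemate) | COc1ccc2c3c(c(=O)n(C)c2c1OC)[C@H](CC(C)C)[C@@H]1[C@H](O3)c2c(c3ccc(OC)c(OC)c3n(C)c2=O)OC1(C)C
F3 | step 4 | 3-(2-bromo-2-methylpropanoyl)-4-hydroxy-7,8-dimethoxy-1-methylquinolin-2(1H)-one | COc1ccc2c(O)c(C(=O)C(C)(C)Br)c(=O)n(C)c2c1OC
F4 | step 4 | 6,7-dimethoxy-2,2,5-trimethylfuro[3,2-c]quinoline-3,4(2H,5H)-dione | COc1ccc2c3OC(C)(C)C(=O)c3c(=O)n(C)c2c1OC
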